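**Retrosynthetic overview**
- The target comes from a tris-O-protected precursor in one thiolate step. The C4 prenyl group on the dihydrobenzofuran comes from an aryl bromide (para-selective NBS) and prenyl-Bpin coupled at the α-carbon.
- The central ArCH2CH2–CH2Ar bond (sp3–sp2) comes from a propyl-Bpin on the chiral dihydrobenzofuran and a reverse-prenylated aryl bromide.
- The resorcinol ring comes from C2v-symmetric 4,6-dibromoresorcinol dipivalate, whose symmetry is broken by one γ-selective (reverse) prenylation.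
- The C2 stereocentre comes from enantioselective hydrogenation of an aromatic 2-(2-hydroxypropan-2-yl)benzofuran (key step), made from eugenol by ortho-iodination and Sonogashira/cyclization.
- Ring order: both benzene rings are bought; the furan ring is built aromatic (step 4) and then dearomatized to the (R)-dihydrofuran (step 6).

Assumption: the stereocentre in the given SMILES is read as (2R); compounds 1, 3, 5 and 7 are taken as commercial.

**Step 1**
Reactants: 1 4,6-dibromobenzene-1,3-diol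
Product: 2 4,6-dibromo-1,3-phenylene bis(2,2-dimethylpropanoate)
Conditions: PivCl (2.3 equiv), Et3N, DMAP (cat.), CH2Cl2, 0 °C → rt
Reagents that add atoms: pivaloyl chloride, CC(C)(C)C(Cl)=O
Why: Simple O-acylation; the pivalates tolerate the aqueous-base Pd steps, deactivate this ring toward NBS in step 8, and are removed by the final thiolate.

**Step 2**
Reactants: 2 4,6-dibromo-1,3-phenylene bis(2,2-dimethylpropanoate) (2.5 equiv); 3 4,4,5,5-tetramethyl-2-(3-methylbut-2-en-1-yl)-1,3,2-dioxaborolane (prenyl-Bpin)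
Product: 4 4-bromo-6-(2-methylbut-3-en-2-yl)-1,3-phenylene bis(2,2-dimethylpropanoate)
Conditions: Pd(OAc)2 (3 mol %), 1,1'-bis(di-tert-butylphosphino)ferrocene (3.6 mol %), aq K3PO4, THF, 60 °C; excess 2 recovered
Reagents that add atoms: none
Why: Symmetry-breaking γ-selective Suzuki–Miyaura allylation: the two C–Br bonds of 2 are equivalent so one coupling gives a single isomer, SE2' transmetalation puts Pd on the tertiary carbon, and the wide-bite-angle bisphosphine blocks σ–π–σ equilibration so reductive elimination gives the reverse-prenyl group.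

**Step 3**
Reactants: 5 eugenol (4-allyl-2-methoxyphenol)
Product: 6 4-allyl-2-iodo-6-methoxyphenol
Conditions: I2 (1.05 equiv), KI, NaHCO3, THF/H2O, 0 °C → rt
Reagents that add atoms: iodine, II
Why: Electrophilic aromatic iodination of the phenoxide at its only free ortho position, which is much faster than (reversible) iodine addition to the isolated allyl alkene.

**Step 4**
Reactants: 6 4-allyl-2-iodo-6-methoxyphenol; 7 2-methylbut-3-yn-2-ol
Product: 9 2-(5-allyl-7-methoxy-1-benzofuran-2-yl)propan-2-ol, via o-alkynylphenol 8 (not isolated)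
Conditions: PdCl2(PPh3)2 (3 mol %), CuI (5 mol %), Et3N, DMF, 60 °C
Reagents that add atoms: none
Why: Sonogashira coupling followed in the same pot by Cu/Pd-promoted 5-endo-dig hydroalkoxylation of the o-alkynylphenol (heteroannulation), which places the CMe2OH carbon at C2.

**Step 5**
Reactants: 9 2-(5-allyl-7-methoxy-1-benzofuran-2-yl)propan-2-ol
Product: 10 2-{7-methoxy-5-[3-(4,4,5,5-tetramethyl-1,3,2-dioxaborolan-2-yl)propyl]-1-benzofuran-2-yl}propan-2-ol
Conditions: HBpin (2.5 equiv), [Ir(cod)Cl]2 (1.5 mol %), dppm (3 mol %), CH2Cl2, rt; MeOH quench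
Reagents that add atoms: pinacolborane, B1OC(C)(C)C(C)(C)O1
Why: Ir-catalysed anti-Markovnikov hydroboration of the terminal alkene turns the allyl group into a hydrogenation-stable coupling handle without touching the aromatic furan; excess HBpin covers transient O-borylation of the carbinol, reversed by MeOH.

**Step 6 (key step)**
Reactants: 10 2-{7-methoxy-5-[3-(4,4,5,5-tetramethyl-1,3,2-dioxaborolan-2-yl)propyl]-1-benzofuran-2-yl}propan-2-ol
Product: 11 2-{(2R)-7-methoxy-5-[3-(4,4,5,5-tetramethyl-1,3,2-dioxaborolan-2-yl)propyl]-2,3-dihydro-1-benzofuran-2-yl}propan-2-ol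
Conditions: [Ru(cod)(2-methylallyl)2] (5 mol %), SINpEt·HBF4 (10 mol %, antipode delivering H to the C2 Si face), KOt-Bu (12 mol %), H2 (60 bar), n-hexane, 25–40 °C
Reagents that add atoms: none
Why: Ru–bis(NHC)-catalysed asymmetric hydrogenation of a 2-substituted benzofuran (dearomatization) reduces only the furan C2=C3 bond, and catalyst-controlled delivery of H2 to the Si face of C2 sets the 2R centre; the substrate has no other alkene or halide.

**Step 7**
Reactants: 11 2-{(2R)-7-methoxy-5-[3-(4,4,5,5-tetramethyl-1,3,2-dioxaborolan-2-yl)propyl]-2,3-dihydro-1-benzofuran-2-yl}propan-2-ol; 4 4-bromo-6-(2-methylbut-3-en-2-yl)-1,3-phenylene bis(2,2-dimethylpropanoate) (1.2 equiv)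
Product: 12 4-{3-[(2R)-2-(2-hydroxypropan-2-yl)-7-methoxy-2,3-dihydro-1-benzofuran-5-yl]propyl}-6-(2-methylbut-3-en-2-yl)-1,3-phenylene bis(2,2-dimethylpropanoate)
Conditions: Pd(OAc)2 (5 mol %), RuPhos (10 mol %), K3PO4, toluene/H2O (10:1), 85 °C
Reagents that add atoms: none
Why: B-alkyl Suzuki–Miyaura sp3–sp2 coupling of a primary alkyl-Bpin, with a bulky dialkylbiarylphosphine suppressing β-hydride elimination; the vinyl group, pivalates and free carbinol are tolerated and the C2 centre is remote.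

**Step 8**
Reactants: 12 4-{3-[(2R)-2-(2-hydroxypropan-2-yl)-7-methoxy-2,3-dihydro-1-benzofuran-5-yl]propyl}-6-(2-methylbut-3-en-2-yl)-1,3-phenylene bis(2,2-dimethylpropanoate)
Product: 13 4-{3-[(2R)-4-bromo-2-(2-hydroxypropan-2-yl)-7-methoxy-2,3-dihydro-1-benzofuran-5-yl]propyl}-6-(2-methylbut-3-en-2-yl)-1,3-phenylene bis(2,2-dimethylpropanoate)
Conditions: NBS (1.05 equiv), MeCN, 0 °C → rt, dark
Reagents that add atoms: N-bromosuccinimide, O=C1CCC(=O)N1Br
Why: Electrophilic aromatic bromination para to the methoxy group (C4), as with 3,5-dialkylanisoles where NBS/MeCN attacks the para position between two alkyl groups; the dipivalate ring is deactivated and the hindered monosubstituted vinyl is inert under these polar, non-radical conditions.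

**Step 9**
Reactants: 13 4-{3-[(2R)-4-bromo-2-(2-hydroxypropan-2-yl)-7-methoxy-2,3-dihydro-1-benzofuran-5-yl]propyl}-6-(2-methylbut-3-en-2-yl)-1,3-phenylene bis(2,2-dimethylpropanoate); 3 4,4,5,5-tetramethyl-2-(3-methylbut-2-en-1-yl)-1,3,2-dioxaborolane (2 equiv)
Product: 14 4-{3-[(2R)-2-(2-hydroxypropan-2-yl)-7-methoxy-4-(3-methylbut-2-en-1-yl)-2,3-dihydro-1-benzofuran-5-yl]propyl}-6-(2-methylbut-3-en-2-yl)-1,3-phenylene bis(2,2-dimethylpropanoate)
Conditions: Pd(OAc)2 (5 mol %), XPhos (10 mol %), aq K3PO4, THF, 65 °C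
Reagents that add atoms: none
Why: α-Selective Suzuki–Miyaura allylation: on this di-ortho-substituted aryl–Pd the tertiary σ-allyl cannot reductively eliminate, so with a monodentate phosphine it shifts (σ–π–σ) to the primary terminus and gives the linear prenyl group.

**Step 10**
Reactants: 14 4-{3-[(2R)-2-(2-hydroxypropan-2-yl)-7-methoxy-4-(3-methylbut-2-en-1-yl)-2,3-dihydro-1-benzofuran-5-yl]propyl}-6-(2-methylbut-3-en-2-yl)-1,3-phenylene bis(2,2-dimethylpropanoate)
Product: 15 4-{3-[(2R)-7-hydroxy-2-(2-hydroxypropan-2-yl)-4-(3-methylbut-2-en-1-yl)-2,3-dihydro-1-benzofuran-5-yl]propyl}-6-(2-methylbut-3-en-2-yl)benzene-1,3-diol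
Conditions: NaSEt (8 equiv), DMF, 110 °C, Ar; aq NH4Cl work-up
Reagents that add atoms: none
Why: Thiolate SN2 O-demethylation and thiolysis of both aryl pivalates in one pot under non-acidic conditions, so the prenyl and reverse-prenyl groups, the tertiary alcohol and the C2 ether stereocentre are untouched.

**Compound list**
1 | 4,6-dibromobenzene-1,3-diol | Oc1cc(O)c(Br)cc1Br | starting material
2 | 4,6-dibromo-1,3-phenylene bis(2,2-dimethylpropanoate) | CC(C)(C)C(=O)Oc1cc(OC(=O)C(C)(C)C)c(Br)cc1Br | intermediate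
3 | 4,4,5,5-tetramethyl-2-(3-methylbut-2-en-1-yl)-1,3,2-dioxaborolane | CC(C)=CCB1OC(C)(C)C(C)(C)O1 | starting material
4 | 4-bromo-6-(2-methylbut-3-en-2-yl)-1,3-phenylene bis(2,2-dimethylpropanoate) | C=CC(C)(C)c1cc(Br)c(OC(=O)C(C)(C)C)cc1OC(=O)C(C)(C)C | intermediate
5 | eugenol (4-allyl-2-methoxyphenol) | C=CCc1ccc(O)c(OC)c1 | starting material
6 | 4-allyl-2-iodo-6-methoxyphenol | C=CCc1cc(I)c(O)c(OC)c1 | intermediate
7 | 2-methylbut-3-yn-2-ol | C#CC(C)(C)O | starting material
8 | 4-allyl-2-(3-hydroxy-3-methylbut-1-yn-1-yl)-6-methoxyphenol | C=CCc1cc(C#CC(C)(C)O)c(O)c(OC)c1 | intermediate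
9 | 2-(5-allyl-7-methoxy-1-benzofuran-2-yl)propan-2-ol | C=CCc1cc(OC)c2oc(C(C)(C)O)cc2c1 | intermediate
10 | 2-{7-methoxy-5-[3-(4,4,5,5-tetramethyl-1,3,2-dioxaborolan-2-yl)propyl]-1-benzofuran-2-yl}propan-2-ol | COc1cc(CCCB2OC(C)(C)C(C)(C)O2)cc2cc(C(C)(C)O)oc12 | intermediate
11 | 2-{(2R)-7-methoxy-5-[3-(4,4,5,5-tetramethyl-1,3,2-dioxaborolan-2-yl)propyl]-2,3-dihydro-1-benzofuran-2-yl}propan-2-ol | COc1cc(CCCB2OC(C)(C)C(C)(C)O2)cc2c1O[C@@H](C(C)(C)O)C2 | intermediate
12 | 4-{3-[(2R)-2-(2-hydroxypropan-2-yl)-7-methoxy-2,3-dihydro-1-benzofuran-5-yl]propyl}-6-(2-methylbut-3-en-2-yl)-1,3-phenylene bis(2,2-dimethylpropanoate) | COc1cc(CCCc2cc(C(C)(C)C=C)c(OC(=O)C(C)(C)C)cc2OC(=O)C(C)(C)C)cc2c1O[C@@H](C(C)(C)O)C2 | intermediate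
13 | 4-{3-[(2R)-4-bromo-2-(2-hydroxypropan-2-yl)-7-methoxy-2,3-dihydro-1-benzofuran-5-yl]propyl}-6-(2-methylbut-3-en-2-yl)-1,3-phenylene bis(2,2-dimethylpropanoate) | COc1cc(CCCc2cc(C(C)(C)C=C)c(OC(=O)C(C)(C)C)cc2OC(=O)C(C)(C)C)c(Br)c2c1O[C@@H](C(C)(C)O)C2 | intermediate
14 | 4-{3-[(2R)-2-(2-hydroxypropan-2-yl)-7-methoxy-4-(3-methylbut-2-en-1-yl)-2,3-dihydro-1-benzofuran-5-yl]propyl}-6-(2-methylbut-3-en-2-yl)-1,3-phenylene bis(2,2-dimethylpropanoate) | COc1cc(CCCc2cc(C(C)(C)C=C)c(OC(=O)C(C)(C)C)cc2OC(=O)C(C)(C)C)c(CC=C(C)C)c2c1O[C@@H](C(C)(C)O)C2 | intermediate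
15 | 4-{3-[(2R)-7-hydroxy-2-(2-hydroxypropan-2-yl)-4-(3-methylbut-2-en-1-yl)-2,3-dihydro-1-benzofuran-5-yl]propyl}-6-(2-methylbut-3-en-2-yl)benzene-1,3-diol | C=CC(C)(C)c1cc(CCCc2cc(O)c3c(c2CC=C(C)C)C[C@H](C(C)(C)O)O3)c(O)cc1O | target

**Step count**
Total: 10 steps. Longest linear sequence: 8 steps (5 → 6 → 9 → 10 → 11 → 12 → 13 → 14 → 15); the ring A branch (1 → 2 → 4) is 2 steps.

**Three steps most likely to fail**

Step 6. The hydrogenation is untested on a benzofuran carrying a free tertiary carbinol at C2, so conversion or ee may fall short; which ligand antipode gives 2R must be fixed by a test run. The fallback sets out from eugenol 5 and comes back at 11, closing the ring by epoxide opening instead. C-Prenylation of sodium eugenolate (NaH, toluene, prenyl bromide) gives 4-allyl-2-methoxy-6-(3-methylbut-2-en-1-yl)phenol F1. Silylation (TBSCl, imidazole) gives [4-allyl-2-methoxy-6-(3-methylbut-2-en-1-yl)phenoxy](tert-butyl)dimethylsilane F2. Shi epoxidation with the L-fructose-derived ketone (Oxone, pH 10.5), which leaves the monosubstituted allyl alkene alone, gives tert-butyl(4-allyl-2-{[(2S)-3,3-dimethyloxiran-2-yl]methyl}-6-methoxyphenoxy)dimethylsilane F3. TBAF frees 4-allyl-2-{[(2S)-3,3-dimethyloxiran-2-yl]methyl}-6-methoxyphenol F4, whose phenoxide opens the epoxide 5-exo with inversion to 2-[(2R)-5-allyl-7-methoxy-2,3-dihydro-1-benzofuran-2-yl]propan-2-ol F5. Ir-catalysed hydroboration of F5 with pinacolborane under the conditions of step 5 gives 11.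

Step 2. The quaternary carbon must form ortho to a pivalate; linear (α) prenylation or double coupling may compete. The fallback sets out from 2 and comes back at 4, fixing the quaternary carbon by enolate arylation. Pd-catalysed α-arylation of isobutyraldehyde with excess 2 (Pd(OAc)2, XPhos, Cs2CO3, dioxane, 80 °C) gives 4-bromo-6-(2-methyl-1-oxopropan-2-yl)-1,3-phenylene bis(2,2-dimethylpropanoate) F6. Wittig methylenation (Ph3P=CH2, THF, −78 → 0 °C) turns the aldehyde into the vinyl group and gives 4.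

Step 9. The bromide is electron-rich and flanked on both sides, so the allylboronate coupling may be slow. The fallback sets out from 13 and comes back at 14, using a smaller allyl group and then extending it. Stille coupling with allyltributylstannane (Pd(Pt-Bu3)2, dioxane, 90 °C) gives 4-{3-[(2R)-2-(2-hydroxypropan-2-yl)-7-methoxy-4-(prop-2-en-1-yl)-2,3-dihydro-1-benzofuran-5-yl]propyl}-6-(2-methylbut-3-en-2-yl)-1,3-phenylene bis(2,2-dimethylpropanoate) F7. Cross-metathesis with 2-methylbut-2-ene (Grubbs II, CH2Cl2, 40 °C) converts the allyl into the prenyl group and gives 14; the vinyl group next to the quaternary carbon on the other ring does not take part.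

**Further compounds**
F1 | step 6 | 4-allyl-2-methoxy-6-(3-methylbut-2-en-1-yl)phenol | C=CCc1cc(CC=C(C)C)c(O)c(OC)c1
F2 | step 6 | [4-allyl-2-methoxy-6-(3-methylbut-2-en-1-yl)phenoxy](tert-butyl)dimethylsilane | C=CCc1cc(CC=C(C)C)c(O[Si](C)(C)C(C)(C)C)c(OC)c1
F3 | step 6 | tert-butyl(4-allyl-2-{[(2S)-3,3-dimethyloxiran-2-yl]methyl}-6-methoxyphenoxy)dimethylsilane | C=CCc1cc(C[C@@H]2OC2(C)C)c(O[Si](C)(C)C(C)(C)C)c(OC)c1
F4 | step 6 | 4-allyl-2-{[(2S)-3,3-dimethyloxiran-2-yl]methyl}-6-methoxyphenol | C=CCc1cc(C[C@@H]2OC2(C)C)c(O)c(OC)c1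
F5 | step 6 | 2-[(2R)-5-allyl-7-methoxy-2,3-dihydro-1-benzofuran-2-yl]propan-2-ol | C=CCc1cc(OC)c2c(c1)C[C@H](C(C)(C)O)O2
F6 | step 2 | 4-bromo-6-(2-methyl-1-oxopropan-2-yl)-1,3-phenylene bis(2,2-dimethylpropanoate) | O=CC(C)(C)c1cc(Br)c(OC(=O)C(C)(C)C)cc1OC(=O)C(C)(C)C
F7 | step 9 | 4-{3-[(2R)-2-(2-hydroxypropan-2-yl)-7-methoxy-4-(prop-2-en-1-yl)-2,3-dihydro-1-benzofuran-5-yl]propyl}-6-(2-methylbut-3-en-2-yl)-1,3-phenylene bis(2,2-dimethylpropanoate) | COc1cc(CCCc2cc(C(C)(C)C=C)c(OC(=O)C(C)(C)C)cc2OC(=O)C(C)(C)C)c(CC=C)c2c1O[C@@H](C(C)(C)O)C2
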